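Late in the winter run Z stands nearer to Q than late in the autumn run: Z over Q, as fractions of the E charged, is 0.801 at 112 °C against 0.636 at 90 °C. I must choose the temperature to charge.

| flask | E | D | temperature | remark | time |
|---|---|---|---|---|---|
| autumn | 0.11 M | 0.066 M | 90 °C | run made earlier |  |
| winter | 0.11 M | 0.26 M | 112 °C | run made earlier |  |
| south-east | 0.11 M | 0.132 M | 80 °C |  | 5.0 d |
| south | 0.11 M | 0.132 M | 100 °C |  | 5.0 d |
| south-west | 0.11 M | 0.132 M | 120 °C |  | 5.0 d |

autumn run (percent of the E charged)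

| time / d | Q / % | Z / % |
|---|---|---|
| 0.500 | 3.9 | 0.2 |
| 1.04 | 5.5 | 0.6 |
| 1.67 | 6.0 | 2.9 |
| 2.50 | 10.7 | 6.9 |
| 3.00 | 10.9 | 6.5 |
| 4.00 | 12.7 | 8.4 |

winter run (percent of the E charged)

| time / h | Q / % | Z / % |
|---|---|---|
| 4.00 | 8.3 | 5.5 |
| 8.00 | 11.5 | 6.8 |
| 12.0 | 11.6 | 11.8 |
| 15.0 | 14.1 | 12.2 |
| 20.0 | 16.7 | 11.6 |
| 25.0 | 16.8 | 15.2 |
| 30.0 | 17.8 | 14.3 |

(scatter of a reading: 1 percentage point)

1. the flask that comes out highest in share of Q in all that became Q or Z, or "all alike" when all lie within 1.5 percentage points (south-east / south / south-west / all alike)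
2. share of Q in all that became Q or Z, south-east
3. share of Q in all that became Q or Z, south
4. share of Q in all that became Q or Z, south-west



I read these ratios as resting ratios K of Q and Z, an equilibrium constant, and I set the difference in D between the two runs aside. Integrating van 't Hoff with the heat held constant puts ln K on a straight line in reciprocal absolute temperature. Its slope gives the tilt, the heat of Q going to Z: 12.2 kJ mol⁻¹. This is a rough reading, since a scatter of 1 percentage point sits on small readings.

The resting share of Q is then 63.8% in south-east, 58.5% in south and 53.6% in south-west. The spread of 10 points is wider than the margin, so I charge south-east. Q comes first, as autumn's 3.9% against 0.2% at 0.500 d shows, so if south-east is still moving at the asked time I expect it to stand above 63.8%.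

The forecast also picks south-east, with 72% (62% to 82%), 58% (53% to 64%) and 53% (47% to 59%). Its ground is that “this looks like a Q⇌Z equilibrium”. Its south-east figure is higher than my resting share.

The flasks give 70.5%, 58.7% and 50.2%, so south-east comes out highest, as the forecast said.

    2 L → X (k = 0.420 M⁻¹ h⁻¹, Ea = 96.0 kJ mol⁻¹)
    E ⇌ G (K = 0.190, k = 0.310 h⁻¹, Ea = 106 kJ mol⁻¹, ΔH = −22.0 kJ mol⁻¹)
    D → L (k = 0.00990 h⁻¹, Ea = 121 kJ mol⁻¹)
    Q ⇌ Z (K = 0.480, k = 0.0270 h⁻¹, Ea = 107 kJ mol⁻¹, ΔH = 21.0 kJ mol⁻¹)
    G + L → Q (k = 0.660 M⁻¹ h⁻¹, Ea = 85.0 kJ mol⁻¹)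
    (constants at 80 °C)

South-east has 30% of its D left at 5.00 d and stands at 67.6% at 50.0 d. In south-west Q and Z relax with a half-life of 0.314 h, short against 5.0 d, and its share stays at 50.2% at 50.0 d. South stays at 58.7%. I read both as resting: Z over Q goes from 0.703 to 0.994, a tilt of 21.1 kJ mol⁻¹, steeper than my 12.2 kJ mol⁻¹. Carried from south-west to a like flask at 145 °C, it gives a resting share of 40.6%. That flask gives 40.7%.

Readings and results were generated by integration on assumed constants, and the scatter is random.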